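The autocatalytic step overtakes the plain addition of X to Z at a very low level of X.Z. Both carry the factor c(X)·c(Z), so they run equally fast when c(X.Z) equals 6.36 × 10⁻⁵ M, the take-over level, which is the zero of my scale and 0.0636% of the X charged.

in all of them: X 0.10 M

| flask | Z | time | remark |
|---|---|---|---|
| gamma | 0.500 M (fed, over 10.0 d) | 10 d | a stirred flask in which Z is dosed at a steady rate over 10.0 d without added volume, worked up at 10 d |
| beta | 0.500 M | 10 d | everything together in a closed stirred flask, run for 10 d |
| theta | 0.500 M | 10 d | a tube with plug flow, the mixed feed as stated, residence time 10 d |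
| eta | 0.500 M |  | one stirred flow tank at steady state, fed with the mixture as stated, mean residence time 10 d |

    X + Z + X.Z → 2 X.Z (k1 = 3.3 × 10⁻⁴ M⁻² s⁻¹)
    X + Z → X.Z (k2 = 2.1 × 10⁻⁸ M⁻¹ s⁻¹)
    X.Z → E (k3 = 2.3 × 10⁻⁹ s⁻¹)
    X ⇌ L (K4 = 3.1, k4 = 4.9 × 10⁻⁶ s⁻¹)
    Z + X.Z → Z.X.Z (k5 = 1.6 × 10⁻⁶ M⁻¹ s⁻¹)

- the stated concentrations are those of everything mixed, before any reaction; amounts are the same in each set-up
- the feed brings no volume worth counting
- run time (gamma): 10 d

- the set-up with the highest amount of X.Z at the outlet or at the end, in percent of the X put in ("none" if the first two lie within 2 percentage points) (gamma / beta / theta / eta / none)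
- amount of X.Z at the outlet or at the end, in percent of the X put in, gamma
- amount of X.Z at the outlet or at the end, in percent of the X put in, beta
- amount of X.Z at the outlet or at the end, in percent of the X put in, theta
- amount of X.Z at the outlet or at the end, in percent of the X put in, eta

I reckon in rates. In beta, X.Z multiplies at 1.43 d⁻¹ at the start, a doubling every 0.485 d, and the tube theta is the same flask read along its length. Two things slow this. The drain of X to L, relaxing at 0.560 d⁻¹, brings the rate, once X has relaxed, down to a factor 0.244 of its starting value. The passing into Z.X.Z, pseudo-first-order at 0.0691 d⁻¹ with c(Z) held at its charge, subtracts a further 4.83% of the starting rate. I drop the passing into E, since its half-life 3500 d is far longer than the time 10 d. Summed over the run, 14.3 undisturbed e-foldings shrink to 4.70. By this reckoning X.Z ends at the take-over level times exp(N) less one, which gives 6.96% for beta and 6.96% for theta.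

In gamma, c(Z) climbs from zero while X drains, so the same sum weighted by dosed Z gives fewer e-foldings, 1.73, and 0.295%.

The stirred tank eta holds X.Z at its outlet concentration, so at steady state, with c(Z) again taken at its charge, growth equals washout plus loss, 0.169 d⁻¹, which is less than the growth at the charge. By this reckoning X sits at 11.9% of its charge and L at 21.2%, and with E dropped as before, the rest divides between X.Z and Z.X.Z as one to 0.691, giving 39.6%. My ranking puts eta first.

The forecast gives 0.33% for gamma, 7% for beta, 7% for theta and 40% for eta, with eta best, since the tank “runs permanently on the ignited branch”. The simulation gives 0.343%, 6.15%, 6.15% and 39.9% in that order, with eta best.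

In beta, the autocatalytic step runs while X sinks to 21.0% of its charge, and X.Z ends at 96.6 times the take-over level, with 1.40% of the X standing as Z.X.Z. In gamma, the same step runs while Z is still arriving and X ends at 24.5% of its charge, with X.Z at 5.40 times that level, whereas in the tank eta X stands at 0.0133 M everywhere in the vessel, with X.Z at 627 times that level and Z.X.Z at 22.9% of the X charged.

(All constants are invented; the result is computed.)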